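The slow way out of double product is its reaction with partner, at 0.0150 h⁻¹ with partner at full charge, slower than the 0.10 h⁻¹ of its breakdown into side product B.

    double product → side product B (k1 = 0.10 h⁻¹)
    substrate + released group → side product A (k2 = 8.9 L mol⁻¹ h⁻¹)
    partner + first product → double product + released group (k3 = 20 L mol⁻¹ h⁻¹)
    partner + double product → triple product + released group (k4 = 0.23 L mol⁻¹ h⁻¹)
    substrate + partner → first product + released group (k5 = 5.4 L mol⁻¹ h⁻¹)

| setting | north-west | east | south-west | north-east |
|---|---|---|---|---|
| substrate | 0.012 M | 0.025 M | 0.050 M | 0.10 M |
| partner | 0.0650 M | 0.0650 M | 0.0650 M | 0.0650 M |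
| time | 40 h | 40 h | 40 h | 40 h |

1. [triple product] at the end for north-west, east, south-west, north-east, in this order
2. the shape of the row from first to last (falls all the way / rises all the way / hardly changes / rises, then falls / falls, then rises)

Write b for the partner concentration. Double product goes to triple product at k4·b and to side product B at k1, and the two rates are equal at the even-split level K = k1/k4 = 0.435 M. The branching share to triple product is therefore b/(b + K).

The curve of b is replaced by its mean. Each substrate that reaches double product costs 2 partner, so b falls on a straight line. Loss to side product A is not counted. Each row gives the mean b, the share and the triple product: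

- north-west: 0.0530 M; 10.9%; 0.00130 M
- east: 0.0400 M; 8.42%; 0.00211 M
- south-west: 0.0325 M; 6.96%; 0.00226 M
- north-east: 0.0325 M; 6.96%; 0.00226 M

From north-west to east the share drops, but the charge is twice as large, so the east row stands higher. The south-west row reads the same as the north-east row because the partner that substrate would ask for in south-west, 0.100 M, exceeds the charge, and the reckoning then caps double product at 0.0325 M.

That equality is where the mean must be checked. In north-east, partner starts with a half-life of 1.28 h, shorter than the 6.93 h of double product, so double product there meets partner well below the mean. This reckoning therefore commits to a row that rises and then stands level, and it holds its north-east figure to be too high.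

The forecast gives 8.800 × 10⁻⁴ M, 0.0011 M, 9.000 × 10⁻⁴ M and 3.000 × 10⁻⁴ M, shape rises, then falls, holding that “substrate-rich runs use up the partner and lose substrate to the released group”.

The flasks give 9.26 × 10⁻⁴ M, 0.00119 M, 9.18 × 10⁻⁴ M and 2.62 × 10⁻⁴ M, shape rises, then falls. In north-west, with 69% of the partner left, breakdown uses double product 9.7 times faster than partner does at 40.0 h, and K turns that partner into a share of 9.34%, against 9.77% of the two products stored at 400 h. In east, 46% of the partner left gives a share of 6.41% by K, against a simulated 7.13%.

The constants were set for the occasion, and the outcome is calculated.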